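The disconnection cuts both bonds at the side-chain carbon C1': the C6–C1' bond to ring A and the O–acyl bond. C1' carries the ring A aryl group, an acyloxy oxygen and the homoprenyl chain, so it is an aldehyde carbon in disguise. One nickel-catalysed enantioconvergent reductive coupling joins a ring A aryl bromide, 4-methylpent-3-enal and 3-methylbut-2-enoyl chloride (through the racemic 1-chloroalkyl ester) and sets the (R) centre. The precursor is the leuco triacetate of naphthazarin monomethyl ether, brominated at C6, whose only ortho neighbour is the C5 methoxy group. Acetate removal and oxidation of ring B then give the quinone.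

Key step: step 5

Numbering used for all compounds: ring B is C1–C4 (C1 and C4 oxygenated); ring A is C5 (OMe), C6 (side chain), C7 (H), C8 (oxygen); the side chain is C1' (stereocentre), C2', C3'=C4'. CIP analysis of the target gives (R) at C1' (O > C6 > C2' > H).

Assumption: the sense of induction of the bis(oxazoline) ligand in step 5 cannot be predicted with confidence, so the ligand antipode that delivers (R) would be fixed in a test reaction; both antipodes are available.

Step 1
Reactants: 1 naphthazarin (5,8-dihydroxynaphthalene-1,4-dione)
Product: 2 5-hydroxy-8-methoxynaphthalene-1,4-dione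
Conditions: MeI (excess), Ag2O (0.6 equiv), CHCl3, rt, dark; chromatography (unreacted 1 recycled)
Reagents that add atoms: iodomethane, CI
Why: Ag2O-promoted Williamson-type O-methylation, held at the mono-ether by limiting the silver oxide; because the naphthazarin tautomers interconvert, methylation of either hydroxyl should give the same quinone with the methyl ether on the benzenoid ring.

Step 2
Reactants: 2 5-hydroxy-8-methoxynaphthalene-1,4-dione
Product: 3 5-methoxynaphthalene-1,4,8-triyl triacetate
Conditions: Zn dust, Ac2O, NaOAc (cat.), rt to 60 °C
Reagents that add atoms: acetic anhydride, CC(=O)OC(C)=O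
Why: Reductive acetylation: Zn reduces the quinone and the hydroquinone is trapped with the phenol as an air-stable triacetate, which leaves the methoxy group as the only strong donor on the naphthalene.

Step 3
Reactants: 3 5-methoxynaphthalene-1,4,8-triyl triacetate
Product: 4 6-bromo-5-methoxynaphthalene-1,4,8-triyl triacetate
Conditions: NBS (1.05 equiv), MeCN, 0 °C to rt, dark
Reagents that add atoms: N-bromosuccinimide, O=C1CCC(=O)N1Br
Why: Electrophilic aromatic bromination: the acetoxy groups are weak donors, so the methoxy group should direct the bromine to its free ortho carbon C6, the para carbon C8 being occupied.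

Step 4
Reactants: 5 4-methylpent-3-en-1-ol
Product: 6 4-methylpent-3-enal
Conditions: Dess–Martin periodinane, NaHCO3, CH2Cl2, 0 °C to rt; filtered through silica, used at once as a dry solution
Reagents that add atoms: none
Why: Dess–Martin oxidation under buffered, non-enolising conditions should stop at the β,γ-unsaturated aldehyde without moving the alkene into conjugation, and immediate use avoids loss of the volatile product.

Step 5
Reactants: 4 6-bromo-5-methoxynaphthalene-1,4,8-triyl triacetate, 6 4-methylpent-3-enal (slight excess over 7), 7 3-methylbut-2-enoyl chloride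
Product: 9 (R)-4-methyl-1-(1,4,8-triacetoxy-5-methoxynaphthalen-6-yl)pent-3-enyl 3-methylbut-2-enoate, via racemic 1-chloro-4-methylpent-3-enyl 3-methylbut-2-enoate 8 (not isolated)
Conditions: 6 + 7, ZnCl2 (cat.), CH2Cl2, −20 to 0 °C; then added to 4, NiBr2(dme) (10 mol%), cyclopropylidene-bridged indane-fused bis(oxazoline) (12 mol%), Mn powder, NaI, DMA, 0 °C
Reagents that add atoms: none
Why: Proposed new method: ZnCl2 first adds the acyl chloride across the aldehyde carbonyl to give racemic 8; oxidative addition of the C6–Br bond of 4 to zerovalent nickel then gives an aryl complex of divalent nickel, halogen-atom transfer from 8 to a monovalent nickel species turns both mirror-image forms of the chloroester into the same flat, oxygen-stabilised C1' radical, this radical adds to the ligand-bound aryl nickel centre, and the resulting trivalent nickel releases the C6–C1' bond by reductive elimination while Mn closes the cycle. The closest known reaction types are the nickel-catalysed enantioconvergent coupling of racemic 1-haloalkyl esters, prepared in situ from an aldehyde and an acyl halide, with organozinc reagents, and the nickel-catalysed asymmetric reductive arylation of secondary alkyl chlorides; new here is the union of such an α-acyloxy electrophile with an aryl halide under reducing conditions. No ring is closed. The configuration at C1' is decided by the C2-symmetric bis(oxazoline) on nickel when the radical is captured and the bond is released, so both enantiomers of 8 should converge on the (R) ester. The step needs cross-coupling to win over biaryl formation and dimerisation of the radical, and needs nickel to choose C–Br over the aryl acetate C–O bonds and the new benzylic C–O bond; the substrate helps through its single halide flanked only by the C5 methoxy group, the electron-withdrawing acetates that should speed oxidative addition, and a radical that can form only at the C–Cl bond, while the low temperature and the mild metal reductant protect the esters. The slight excess of 6 ensures that no free acyl chloride, itself a nickel electrophile, reaches the catalyst.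

Step 6
Reactants: 9 (R)-4-methyl-1-(1,4,8-triacetoxy-5-methoxynaphthalen-6-yl)pent-3-enyl 3-methylbut-2-enoate
Product: 11 (R)-1-(8-hydroxy-5-methoxy-1,4-dioxo-1,4-dihydronaphthalen-6-yl)-4-methylpent-3-enyl 3-methylbut-2-enoate, via (R)-4-methyl-1-(1,4,8-trihydroxy-5-methoxynaphthalen-6-yl)pent-3-enyl 3-methylbut-2-enoate 10 (not isolated)
Conditions: K2CO3 (cat.), degassed MeOH, 0 °C, Ar; pH 7 buffer/EtOAc; then Ag2O, Et2O, rt
Reagents that add atoms: none
Why: Base-catalysed transesterification should remove the three aryl acetates far faster than the hindered, conjugated secondary ester, and Ag2O then dehydrogenates the ring B hydroquinone of the triol to the quinone, the C5 methyl ether fixing the quinone in ring B and C1' remaining untouched.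

Compound list
1 | naphthazarin (5,8-dihydroxynaphthalene-1,4-dione) | O=C1C=CC(=O)c2c(O)ccc(O)c12 | starting material
2 | 5-hydroxy-8-methoxynaphthalene-1,4-dione | COc1ccc(O)c2C(=O)C=CC(=O)c12 | intermediate
3 | 5-methoxynaphthalene-1,4,8-triyl triacetate | COc1ccc(OC(C)=O)c2c(OC(C)=O)ccc(OC(C)=O)c12 | intermediate
4 | 6-bromo-5-methoxynaphthalene-1,4,8-triyl triacetate | COc1c(Br)cc(OC(C)=O)c2c(OC(C)=O)ccc(OC(C)=O)c12 | intermediate
5 | 4-methylpent-3-en-1-ol | CC(C)=CCCO | starting material
6 | 4-methylpent-3-enal | CC(C)=CCC=O | intermediate
7 | 3-methylbut-2-enoyl chloride | CC(C)=CC(Cl)=O | starting material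
8 | racemic 1-chloro-4-methylpent-3-enyl 3-methylbut-2-enoate | CC(C)=CCC(Cl)OC(=O)C=C(C)C | intermediate
9 | (R)-4-methyl-1-(1,4,8-triacetoxy-5-methoxynaphthalen-6-yl)pent-3-enyl 3-methylbut-2-enoate | COc1c([C@@H](CC=C(C)C)OC(=O)C=C(C)C)cc(OC(C)=O)c2c(OC(C)=O)ccc(OC(C)=O)c12 | intermediate
10 | (R)-4-methyl-1-(1,4,8-trihydroxy-5-methoxynaphthalen-6-yl)pent-3-enyl 3-methylbut-2-enoate | COc1c([C@@H](CC=C(C)C)OC(=O)C=C(C)C)cc(O)c2c(O)ccc(O)c12 | intermediate
11 | (R)-1-(8-hydroxy-5-methoxy-1,4-dioxo-1,4-dihydronaphthalen-6-yl)-4-methylpent-3-enyl 3-methylbut-2-enoate | COc1c([C@@H](CC=C(C)C)OC(=O)C=C(C)C)cc(O)c2c1C(=O)C=CC2=O | target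

Total step count: 6. Longest linear sequence: 5 steps (steps 1, 2, 3, 5, 6).

Steps most likely to fail

Step 5. The process at risk is slow oxidative addition at the ortho-methoxy aryl bromide, so that the chloroester is consumed by reduction or dimerisation, together with weak facial discrimination when the radical is captured. The fallback uses only known reactions, sets out from 4 and returns at 9. Stille coupling of 4 with tributyl(vinyl)stannane (Pd(PPh3)4, toluene, 100 °C) should give 6-ethenyl-5-methoxynaphthalene-1,4,8-triyl triacetate F1. Lemieux–Johnson cleavage (OsO4 cat., NaIO4, 2,6-lutidine, dioxane/water) should give 6-formyl-5-methoxynaphthalene-1,4,8-triyl triacetate F2. Keck asymmetric allylation (allyltributylstannane, Ti(OiPr)4 and the BINOL antipode that delivers (R), 4 Å sieves, CH2Cl2, −20 °C) should give (R)-1-(1,4,8-triacetoxy-5-methoxynaphthalen-6-yl)but-3-en-1-ol F3. Steglich esterification with 3-methylbut-2-enoic acid (DCC, DMAP, CH2Cl2) should give (R)-1-(1,4,8-triacetoxy-5-methoxynaphthalen-6-yl)but-3-enyl 3-methylbut-2-enoate F4. Cross-metathesis of F4 with 2-methylbut-2-ene (second-generation Grubbs catalyst, 40 °C) should turn the terminal alkene into the trisubstituted one and so arrive at 9; the β,β-disubstituted enoate should not take part.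

Step 6. The process at risk is methanolysis of the side-chain ester while the last acetate is still being cleaved, and base-mediated degradation of the electron-rich triol before it is oxidised. The fallback sets out from 9 and returns at 11, and no longer tries to keep the ester through the unmasking. Exhaustive saponification (LiOH, degassed THF/MeOH/water, 0 °C to rt) should remove all four esters and give (R)-6-(1-hydroxy-4-methylpent-3-enyl)-5-methoxynaphthalene-1,4,8-triol F5, which is not isolated. Neutral work-up and Ag2O should give (R)-8-hydroxy-6-(1-hydroxy-4-methylpent-3-enyl)-5-methoxynaphthalene-1,4-dione F6. Steglich acylation of F6 with 3-methylbut-2-enoic acid (DCC, DMAP cat., CH2Cl2, 0 °C) should esterify the secondary alcohol in preference to the C8 phenol, which is hydrogen-bonded to the C1 carbonyl, and give 11.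

Step 3. The process at risk is a sluggish substitution on the acetate-deactivated arene that, when forced, spreads to C7 or to ring B. The fallback sets out from 1 and returns at 4, and lets a free phenol direct the halogen. Reductive acetylation of 1 (Zn dust, Ac2O, NaOAc) should give naphthalene-1,4,5,8-tetrayl tetraacetate F7. Partial hydrazinolysis (N2H4·H2O, 1 equiv, THF, 0 °C; the four acetates are equivalent, so only one mono-phenol can form) should give 5-hydroxynaphthalene-1,4,8-triyl triacetate F8. NBS (CH2Cl2, 0 °C) should brominate ortho to the free hydroxyl and give 6-bromo-5-hydroxynaphthalene-1,4,8-triyl triacetate F9. Mitsunobu methylation of F9 (MeOH, PPh3, DIAD, THF), chosen because it avoids a free phenoxide that could trigger peri acetyl migration, should give 4.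

Further compounds
F1 | step 5 | 6-ethenyl-5-methoxynaphthalene-1,4,8-triyl triacetate | COc1c(C=C)cc(OC(C)=O)c2c(OC(C)=O)ccc(OC(C)=O)c12
F2 | step 5 | 6-formyl-5-methoxynaphthalene-1,4,8-triyl triacetate | COc1c(C=O)cc(OC(C)=O)c2c(OC(C)=O)ccc(OC(C)=O)c12
F3 | step 5 | (R)-1-(1,4,8-triacetoxy-5-methoxynaphthalen-6-yl)but-3-en-1-ol | COc1c([C@@H](CC=C)O)cc(OC(C)=O)c2c(OC(C)=O)ccc(OC(C)=O)c12
F4 | step 5 | (R)-1-(1,4,8-triacetoxy-5-methoxynaphthalen-6-yl)but-3-enyl 3-methylbut-2-enoate | COc1c([C@@H](CC=C)OC(=O)C=C(C)C)cc(OC(C)=O)c2c(OC(C)=O)ccc(OC(C)=O)c12
F5 | step 6 | (R)-6-(1-hydroxy-4-methylpent-3-enyl)-5-methoxynaphthalene-1,4,8-triol | COc1c([C@@H](CC=C(C)C)O)cc(O)c2c(O)ccc(O)c12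
F6 | step 6 | (R)-8-hydroxy-6-(1-hydroxy-4-methylpent-3-enyl)-5-methoxynaphthalene-1,4-dione | COc1c([C@@H](CC=C(C)C)O)cc(O)c2c1C(=O)C=CC2=O
F7 | step 3 | naphthalene-1,4,5,8-tetrayl tetraacetate | CC(=O)Oc1ccc(OC(C)=O)c2c(OC(C)=O)ccc(OC(C)=O)c12
F8 | step 3 | 5-hydroxynaphthalene-1,4,8-triyl triacetate | Oc1ccc(OC(C)=O)c2c(OC(C)=O)ccc(OC(C)=O)c12
F9 | step 3 | 6-bromo-5-hydroxynaphthalene-1,4,8-triyl triacetate | Oc1c(Br)cc(OC(C)=O)c2c(OC(C)=O)ccc(OC(C)=O)c12
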